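## Analysis of the target

Locants used throughout: drimane carbons C1–C12 (C11 is the methylene on C9, C8=C12 the exocyclic alkene), quinol carbons C1'–C6', glutarate carbons C1''–C5'' (C1'' esterified, C3'' the carbinol). "Albicanyl" means (5S,9S,10S)-drim-8(12)-en-11-yl.

The molecule joins three parts: a trans-decalin (rings A and B), a cyclohexenone epoxide (the quinol ring) attached through C11 to C1', and a 3-hydroxy-3-methylglutaric half-ester on the C4' hydroxymethyl group. It has seven stereocentres. C5, C9 and C10 are those of the drimane chiral pool. C1', C2' and C3' are contiguous (1'S,2'S,3'R): the epoxide oxygen is trans to the C3' hydroxyl and C11 is cis to it. C3'' is R, and it is a stereocentre only because one carboxymethyl arm is esterified and the other is free. The sensitive groups are the α,β-epoxy ketone, the γ-hydroxy enone, the allylic ester (acyl migration to the C3' hydroxyl), the β-hydroxy acid, and the C8=C12 alkene, which isomerises in strong acid and is the most nucleophilic alkene towards electrophilic oxidants. The difficulty is threefold: six differently substituted carbons on one small ring, relating the quinol stereocentres to a remote and non-directing decalin, and a side-chain stereocentre that a symmetrical acyl donor cannot set. The strategy rests on the fact that C3' and C6' are para oxygen-bearing carbons at the quinone oxidation level, with C1'=C2' and C4'=C5' as the two "quinone" double bonds. The ring is therefore a 2,5-disubstituted hydroquinone dimethyl ether in disguise, and a quinone monoketal can differentiate every ring carbon.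

## Retrosynthetic reasoning

Ester bond O–C1'' (28 ⇒ 27 ⇒ 20 + 26). The acyl–oxygen bond is cut late because the half-ester is the most fragile part. An undifferentiated glutaric acyl donor would give both C3'' epimers, so the acid must arrive with its two arms already distinguished. This gives diol 20 and half-ester 26, whose second carboxyl is masked as a silylethyl ester that fluoride removes (27 → 28) without acid or strong base. The forward coupling has to select the primary allylic hydroxyl over the hindered C3' hydroxyl.

Side-chain acid (26 ⇒ 25 ⇒ 24 ⇒ 23 ⇒ 21). No C–C bond is cut. The lactone carbonyl of 21 becomes the carboxyl that 20 will esterify, and C5'' is oxidised to the second carboxyl. Opening the lactone (22, 23) marks the first carboxyl as a benzyl ester; oxidation (24), capping of the new acid (25) and hydrogenolysis free the coupling acid. The stereocentre is safe as long as the two arms are never both free.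

Unmasking (20 ⇒ 19). The C6' ketone and the primary hydroxyl are revealed together from the dimethyl ketal and the silyl ether. The base-sensitive γ-hydroxy epoxy enone therefore appears only after all basic steps.

Epoxide and C3' (19 ⇒ 18 ⇒ 17 ⇒ 16). The C1'–O and C2'–O bonds are cut back to the C1'=C2' alkene. An electrophilic oxidant on a silyl-protected dienol would give the trans arrangement directly, but C1'=C2' carries three allylic oxygens and the unhindered C8=C12 alkene would react first. The oxygen is therefore delivered from the C3' hydroxyl itself, which no isolated alkene can match. That delivery is cis, so C3' is first set with the opposite configuration (16), the epoxide follows it (17), and C3' is then inverted (18 → 19). Inversion after epoxidation also means the ring can no longer aromatise by loss of an alcohol.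

Carbinol C3'–H (16 ⇒ 15). The ring of 15 is flat and the decalin is too far away to bias it, so the C3' configuration has to come from a chiral reduction catalyst. The catalyst distinguishes the α-branched C4' flank from the unbranched C2' flank.

Ketal oxygens (15 ⇒ 14 ⇒ 13). The C3'–O and C6'–O ketal bonds are the two bonds of the key disconnection: anodic addition of two alkoxide units to arene 13 gives bisketal 14. Monohydrolysis then has to unveil the C3' carbonyl and keep the C6' ketal; the alkyl group on C1' and the oxygenated methyl group on C4' both favour that sense.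

Arene (13 ⇒ 12 ⇒ 10 + 4). After removal of one O-methyl group, the benzene ring is cut at C2'–C3', C1'–C6' and C5'–C6'. Alkyne 4 supplies C1' and C2', carbene complex 10 supplies C3', C4' and C5', and a carbonyl ligand supplies C6'. The benzannulation puts the substituted alkyne carbon next to the phenolic carbon, which is exactly the 2,5-pattern needed.

Carbene complex (10 ⇒ 9 ⇒ 8 ⇒ 6 + 7, 6 ⇒ 5). The carbene carbon–alkenyl bond is cut to an alkenyllithium and 7; the alkenyl bromide 6 is the silyl ether of 5.

Alkyne (4 ⇒ 3 ⇒ 2 ⇒ 1). Lactone 1 already contains C11 and the carbon that becomes C1'. Reduction to lactol 2 and one-carbon homologation add C2'. The C8 oxygen is then removed by elimination towards C12, which the equatorial C8–O bond should favour.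

## Alternatives that were turned down

Alternative 1: The decalin is cut at C5–C10 and C8–C9. Heating (or Lewis-acid activation of) trienal A1 would make its (E)-enal add across the tethered (E,E)-1-silyloxydiene and give the bicyclic silyloxy aldehyde A2, closing rings A and B together. In its favour: two rings and four stereocentres arise in one step, the C8 oxygen could become a ketone and be methylenated so that C8=C12 is regiochemically certain (better than the dehydration in step 3), and the design does not depend on a terpene supply. Against it: the dienophile carbon C10 is fully substituted, so the cycloaddition is slow and its endo/exo outcome, which decides the ring fusion, is uncertain. A2 would be racemic without an asymmetric catalyst that is not established for such a hindered enal. A2 is also a β-silyloxy aldehyde with an epimerisable C9 and is prone to elimination. Reaching arene 13 from A2 would still need alkene reduction, oxidation and methylenation at C8, aryl addition and benzylic deoxygenation. The chosen route takes C5, C9 and C10 enantiopure from 1 in three steps.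

Alternative 2: The quinol ring is cut at C3'–C4'. CrCl2 with catalytic NiCl2 would convert the (Z)-β-iodoenone A3 into a vinylchromium species that adds to its own epoxy aldehyde, closing the ring and creating the C3' carbinol of A4, the 4-methoxybenzyl ether of 20. In its favour: every ring carbon is defined in the open chain, so the two regiochemical questions of the chosen route (which ketal hydrolyses, which alkene is epoxidised) do not arise; here it is stronger. Against it: A3 combines an α,β-epoxy aldehyde, a ketone on the quaternary epoxide carbon and an isomerisable iodoenone, and its epoxide must be set on an acyclic precursor relative to the remote decalin, which needs a long linear sequence. The C3' configuration would rest on substrate control by the epoxide with no means of correction in the same step. Large excesses of the chromium salt are also needed. The chosen route offers a short aromatic assembly and catalyst control at C3' in exchange for the regiochemical certainty.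

Alternative 3: The decalin is cut at C4–C5 and C9–C10. Cp2TiCl (a trivalent titanium reagent) would open the terminal epoxide of the epoxyfarnesyl arene A5; the tertiary radical would close rings A and B and terminate as the exocyclic alkene, giving the 3β-hydroxy arene A6. In its favour: the arene is present from the start, the C8=C12 alkene is formed directly and regioselectively (again better than step 3), and A6 could enter the same anodic sequence. Against it: A6 carries a C3 hydroxyl that the target lacks, so two deoxygenation steps are added. The enantiopurity depends on an asymmetric route to the terminal epoxide rather than on an enantiopure terpene. Radical bicyclisations of this kind usually give monocyclic and stereoisomeric by-products. It would be several steps longer to the equivalent of 13, and it changes nothing in the quinol chemistry.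

Key step: step 8

Remark on the chemistry: (R)-mevalonolactone 21 is assumed to be purchasable in enantiopure form; it is the source of C3''.

## Steps

Step 1
Reactants: 1 (+)-sclareolide
Product: 2 sclareolide lactol (anomer mixture)
Conditions: i-Bu2AlH, CH2Cl2, −78 °C; aq. potassium sodium tartrate
Reagents that add atoms: none
Why: Partial reduction of a γ-lactone by i-Bu2AlH stops at the aluminium hemiacetal at low temperature; C5, C8, C9 and C10 are untouched.

Step 2
Reactants: 2 sclareolide lactol
Product: 3 11-ethynyldriman-8α-ol
Conditions: dimethyl (1-diazo-2-oxopropyl)phosphonate, K2CO3, MeOH, rt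
Reagents that add atoms: dimethyl (1-diazo-2-oxopropyl)phosphonate, CC(=O)C(=[N+]=[N-])P(=O)(OC)OC
Why: Seyferth–Gilbert homologation (Ohira–Bestmann variant) acts on the hydroxy aldehyde in equilibrium with the lactol and turns CHO into C≡CH with one added carbon; C11 is a methylene, so nothing can epimerise, and the tertiary C8 hydroxyl is released.

Step 3
Reactants: 3 11-ethynyldriman-8α-ol
Product: 4 11-ethynyldrim-8(12)-ene
Conditions: SOCl2, pyridine, CH2Cl2, −78 °C
Reagents that add atoms: none
Why: E2 dehydration through the tertiary chlorosulfite: the 8α C–O bond is equatorial, so no ring hydrogen on C7 or C9 is antiperiplanar to it and only a hydrogen of the axial C12 methyl can be, which should favour the C8=C12 alkene; endocyclic isomers from an ionising pathway would be removed on AgNO3-impregnated silica.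

Step 4
Reactants: 5 2-bromoprop-2-en-1-ol
Product: 6 (2-bromoallyloxy)(tert-butyl)dimethylsilane
Conditions: TBSCl, imidazole, CH2Cl2, 0 °C to rt
Reagents that add atoms: tert-butyldimethylsilyl chloride, CC(C)(C)[Si](C)(C)Cl
Why: Standard silylation of a primary alcohol; the ether masks the hydroxyl for the lithiation and later withstands methanolic KOH and dilute acetic acid.

Step 5
Reactants: 6 (2-bromoallyloxy)(tert-butyl)dimethylsilane; 7 Cr(CO)6
Product: 10 pentacarbonyl{methoxy[3-(tert-butyldimethylsilyloxy)prop-1-en-2-yl]carbene}chromium, via 2-lithioallyl silyl ether 8 (not isolated), via lithium acylchromate 9 (not isolated)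
Conditions: t-BuLi (2 equiv), Et2O, −78 °C; Cr(CO)6, −78 to 0 °C; Me3OBF4, CH2Cl2, 0 °C
Reagents that add atoms: trimethyloxonium tetrafluoroborate, C[O+](C)C.F[B-](F)(F)F
Why: Fischer carbene synthesis: bromine–lithium exchange, addition of the alkenyllithium to a carbonyl ligand and O-methylation of the acyl metalate; the exchange is kept at −78 °C so that silyl migration from oxygen to carbon (retro-Brook) does not compete.

Step 6
Reactants: 10 alkenyl(methoxy)carbene complex; 4 11-ethynyldrim-8(12)-ene
Product: 12 2-albicanyl-4-methoxy-5-[(tert-butyldimethylsilyloxy)methyl]phenol, via arene tricarbonylchromium complex 11 (not isolated)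
Conditions: THF, 50 °C; then air, MeCN, rt
Reagents that add atoms: none
Why: Dötz benzannulation (alkyne insertion, CO insertion to the vinylketene, 6π-electrocyclisation, tautomerisation); a terminal alkyne places its substituted carbon next to the phenolic carbon, so C1' is ortho to the C6' hydroxyl and the carbene methoxy group ends at C3' beside C4'; air frees the arene from Cr(CO)3.

Step 7
Reactants: 12 phenol
Product: 13 1-albicanyl-2,5-dimethoxy-4-[(tert-butyldimethylsilyloxy)methyl]benzene
Conditions: MeI, K2CO3, acetone, reflux
Reagents that add atoms: iodomethane, CI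
Why: Williamson O-methylation of the only acidic site; it turns the air-sensitive hydroquinone monoether into the robust dimethyl ether needed for electrolysis.

Step 8
Reactants: 13 albicanyl dimethoxyarene
Product: 14 1-albicanyl-3,3,6,6-tetramethoxy-4-[(tert-butyldimethylsilyloxy)methyl]cyclohexa-1,4-diene
Conditions: Pt anode, Pt cathode, undivided cell, 1% KOH in MeOH–THF, 0 °C, constant current
Reagents that add atoms: methanol, CO
Why: The 1,4-dimethoxyarene is the most easily oxidised group in 13; it gives up one electron at the anode to a radical cation, which methoxide captures at a methoxy-bearing ring carbon (C3' or C6'), and the resulting cyclohexadienyl radical is oxidised again and trapped by a second methoxide at the para methoxy-bearing carbon, forming the C3'–O and C6'–O bonds and leaving the ring as a cyclohexa-1,4-diene bisketal. The closest known reaction type is the anodic methoxylation of hydroquinone dimethyl ethers to quinone bisketals in methanolic KOH. No ring is closed and no stereocentre is created, since C3' and C6' each carry two identical methoxy groups. The step needs chemoselectivity for the arene over the C8=C12 alkene and the silyl ether, and attack at the ring rather than at the benzylic positions C11 and CH2OSi. The first is secured by the large gap in oxidation potential between a dialkyl dimethoxybenzene and an unconjugated 1,1-disubstituted alkene. The second is secured by the basic medium, in which methoxide adds to the radical cation faster than a benzylic proton is lost. The primary alkyl silyl ether is stable to cold methanolic KOH, and because hydrogen is evolved at the cathode no chemical oxidant has to be separated from the acid-labile product.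

Step 9
Reactants: 14 quinone bisketal
Product: 15 5-albicanyl-4,4-dimethoxy-2-[(tert-butyldimethylsilyloxy)methyl]cyclohexa-2,5-dien-1-one
Conditions: 5% aq. AcOH–acetone, 0 °C
Reagents that add atoms: water, O
Why: Acid-catalysed monohydrolysis of a quinone bisketal: the C3' ketal ionises faster because its pentadienyl oxocarbenium ion places positive charge on alkyl-substituted C1', whereas ionisation at C6' would place it on C4' beside the inductively withdrawing CH2OSi group; the first carbonyl then deactivates the remaining ketal and the silyl ether is stable to dilute acetic acid.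

Step 10
Reactants: 15 quinone monoketal
Product: 16 (3'R)-5-albicanyl-4,4-dimethoxy-2-[(tert-butyldimethylsilyloxy)methyl]cyclohexa-2,5-dien-1-ol
Conditions: (S)-Me-CBS oxazaborolidine (0.2 equiv), catecholborane, toluene, −78 °C; MeOH; 1 M NaOH wash
Reagents that add atoms: none
Why: Corey–Bakshi–Shibata reduction: the ketone binds the catalyst boron on the side of the unbranched C2' flank, with the α-branched C4' flank as the large group, and by the usual model the (S)-catalyst should give the 3'R alcohol (the enantiomeric catalyst is at hand if the sense proves reversed); catecholborane does not hydroborate C8=C12 at −78 °C, and the basic work-up keeps the dienol from losing methanol and aromatising.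

Step 11
Reactants: 16 (3'R)-dienol
Product: 17 (1'S,2'S,3'S)-cis-epoxy alcohol ketal
Conditions: VO(acac)2 (cat.), t-BuOOH (1.1 equiv), toluene, 0 °C
Reagents that add atoms: tert-butyl hydroperoxide, CC(C)(C)OO
Why: Hydroxyl-directed epoxidation of a cyclic allylic alcohol: the vanadium alkoxide of the C3' hydroxyl delivers oxygen to its own face, so the epoxide is cis to the hydroxyl and, with C3' set as R, is 1'S,2'S; the isolated C8=C12 alkene cannot bind the metal and is left alone, and C1'=C2' should be preferred over C4'=C5' because it carries an alkyl group where the other carries the electron-withdrawing CH2OSi group.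

Step 12
Reactants: 17 cis-epoxy alcohol ketal
Product: 19 (1'S,2'S,3'R)-trans-epoxy alcohol ketal, via trans 4-nitrobenzoate 18 (not isolated)
Conditions: 4-O2NC6H4CO2H, PPh3, DIAD, toluene, 0 °C to rt; then K2CO3, MeOH, 0 °C
Reagents that add atoms: 4-nitrobenzoic acid, O=C(O)c1ccc(cc1)[N+](=O)[O-]
Why: Mitsunobu reaction: SN2 displacement of the allylic oxyphosphonium at C3' by the carboxylate inverts the centre, so the new C3' oxygen is trans to the epoxide; brief methanolysis of the activated ester in the same flask frees the alcohol, and since no enone is present yet the base does no harm.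

Step 13
Reactants: 19 trans-epoxy alcohol ketal
Product: 20 (1'S,2'S,3'R)-1'-albicanyl-1',2'-epoxy-3'-hydroxy-4'-(hydroxymethyl)cyclohex-4'-en-6'-one
Conditions: 48% aq. HF, MeCN, 0 °C to rt
Reagents that add atoms: water, O
Why: Aqueous HF cleaves the primary silyl ether and hydrolyses the dimethyl ketal through an allylic oxocarbenium ion to the enone; the weak acid should spare the epoxide and not isomerise C8=C12, and no stereocentre is touched.

Step 14
Reactants: 21 (R)-mevalonolactone
Product: 23 benzyl (R)-mevalonate, via potassium (R)-mevalonate 22 (not isolated)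
Conditions: KOH (1 equiv), H2O, 40 °C; evaporate; BnBr, DMF, rt
Reagents that add atoms: potassium hydroxide, [K+].[OH-]; benzyl bromide, BrCc1ccccc1
Why: Saponification opens the δ-lactone at the acyl carbon and SN2 alkylation of the carboxylate gives the benzyl ester; the tertiary carbinol is not involved, and the product is used at once because it can relactonise.

Step 15
Reactants: 23 benzyl (R)-mevalonate
Product: 24 (R)-5-benzyloxy-3-hydroxy-3-methyl-5-oxopentanoic acid
Conditions: TEMPO (cat.), PhI(OAc)2, MeCN–H2O, rt
Reagents that add atoms: water, O
Why: Oxoammonium oxidation of the primary alcohol in wet solvent runs through the aldehyde hydrate to the acid; the tertiary alcohol cannot be oxidised and the two termini stay distinct as ester and acid.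

Step 16
Reactants: 24 monobenzyl half-ester
Product: 25 benzyl 2-(trimethylsilyl)ethyl (S)-3-hydroxy-3-methylglutarate
Conditions: Me3SiCH2CH2OH, EDC·HCl, DMAP, CH2Cl2, 0 °C to rt
Reagents that add atoms: 2-(trimethylsilyl)ethanol, C[Si](C)(C)CCO
Why: Steglich esterification of the free acid with a primary alcohol; the descriptor changes from R to S only because the silylethyl arm now outranks the benzyl arm.

Step 17
Reactants: 25 mixed diester
Product: 26 (S)-3-hydroxy-3-methyl-5-oxo-5-[2-(trimethylsilyl)ethoxy]pentanoic acid
Conditions: H2 (1 atm), Pd/C, EtOAc, rt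
Reagents that add atoms: none
Why: Hydrogenolysis removes only the benzyl ester; the silylethyl ester and the tertiary alcohol are inert, so the carboxyl that derives from the lactone carbonyl of 21 is the one set free.

Step 18
Reactants: 20 epoxyquinol diol; 26 silylethyl half-ester
Product: 27 2-(trimethylsilyl)ethyl ester of the target
Conditions: EDC·HCl, DMAP (cat.), CH2Cl2, −20 to 0 °C
Reagents that add atoms: none
Why: Steglich esterification: the primary allylic hydroxyl should react in preference to the C3' hydroxyl, which is secondary and flanked by the epoxide and the substituted alkene, and the tertiary hydroxyl of 26 is not acylated; C3'' is carried in unchanged.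

Step 19
Reactants: 27 silylethyl ester
Product: 28 target half-ester
Conditions: TASF (tris(dimethylamino)sulfonium difluorotrimethylsilicate), DMF, 0 °C; aq. NH4Cl
Reagents that add atoms: none
Why: Fluoride attacks silicon and the 2-(trimethylsilyl)ethyl ester fragments to the carboxylate, ethene and Me3SiF; this weakly basic fluoride source should leave the epoxy enone, the allylic ester and both hydroxyls untouched.

## Compound list

1 | (+)-sclareolide | C[C@]12CCCC([C@@H]1CC[C@@]3([C@@H]2CC(=O)O3)C)(C)C | starting material
2 | sclareolide lactol (hemiacetal carbon as anomer mixture) | C[C@]12CCCC([C@@H]1CC[C@@]3([C@@H]2CC(O)O3)C)(C)C | intermediate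
3 | 11-ethynyldriman-8α-ol (configuration of 1 at C5, C8, C9, C10) | C[C@]12CCCC([C@@H]1CC[C@@](O)([C@@H]2CC#C)C)(C)C | intermediate
4 | 11-ethynyldrim-8(12)-ene | C=C1CC[C@H]2C(C)(C)CCC[C@]2(C)[C@H]1CC#C | intermediate
5 | 2-bromoprop-2-en-1-ol | C=C(Br)CO | starting material
6 | (2-bromoallyloxy)(tert-butyl)dimethylsilane | C=C(Br)CO[Si](C)(C)C(C)(C)C | intermediate
7 | Cr(CO)6 | O=C=[Cr](=C=O)(=C=O)(=C=O)(=C=O)=C=O | starting material
8 | 2-lithioallyl tert-butyldimethylsilyl ether | [Li]C(=C)CO[Si](C)(C)C(C)(C)C | intermediate
9 | lithium pentacarbonyl[2-(silyloxymethyl)acryloyl]chromate | [Li+].[O-]C(C(=C)CO[Si](C)(C)C(C)(C)C)=[Cr](=C=O)(=C=O)(=C=O)(=C=O)=C=O | intermediate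
10 | pentacarbonyl{methoxy[3-(tert-butyldimethylsilyloxy)prop-1-en-2-yl]carbene}chromium | COC(C(=C)CO[Si](C)(C)C(C)(C)C)=[Cr](=C=O)(=C=O)(=C=O)(=C=O)=C=O | intermediate
11 | tricarbonyl(η6-arene)chromium complex of phenol 12 (arene–metal bonding not drawn) | C=C1CC[C@H]2C(C)(C)CCC[C@]2(C)[C@H]1Cc1cc(OC)c(CO[Si](C)(C)C(C)(C)C)cc1O.O=C=[Cr](=C=O)=C=O | intermediate
12 | 2-albicanyl-4-methoxy-5-[(tert-butyldimethylsilyloxy)methyl]phenol (OH at C6', OMe at C3') | C=C1CC[C@H]2C(C)(C)CCC[C@]2(C)[C@H]1Cc1cc(OC)c(CO[Si](C)(C)C(C)(C)C)cc1O | intermediate
13 | 1-albicanyl-2,5-dimethoxy-4-[(tert-butyldimethylsilyloxy)methyl]benzene | C=C1CC[C@H]2C(C)(C)CCC[C@]2(C)[C@H]1Cc1cc(OC)c(CO[Si](C)(C)C(C)(C)C)cc1OC | intermediate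
14 | 1-albicanyl-3,3,6,6-tetramethoxy-4-[(tert-butyldimethylsilyloxy)methyl]cyclohexa-1,4-diene | C=C1CC[C@H]2C(C)(C)CCC[C@]2(C)[C@H]1CC1=CC(OC)(OC)C(CO[Si](C)(C)C(C)(C)C)=CC1(OC)OC | intermediate
15 | 5-albicanyl-4,4-dimethoxy-2-[(tert-butyldimethylsilyloxy)methyl]cyclohexa-2,5-dien-1-one (C3' ketone, C6' ketal) | C=C1CC[C@H]2C(C)(C)CCC[C@]2(C)[C@H]1CC1=CC(=O)C(CO[Si](C)(C)C(C)(C)C)=CC1(OC)OC | intermediate
16 | (3'R)-dienol: 5-albicanyl-4,4-dimethoxy-2-[(tert-butyldimethylsilyloxy)methyl]cyclohexa-2,5-dien-1-ol | C=C1CC[C@H]2C(C)(C)CCC[C@]2(C)[C@H]1CC1=C[C@@H](O)C(CO[Si](C)(C)C(C)(C)C)=CC1(OC)OC | intermediate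
17 | (1'S,2'S,3'S)-cis-epoxy alcohol ketal (epoxide on the face of the C3' hydroxyl) | C=C1CC[C@H]2C(C)(C)CCC[C@]2(C)[C@H]1C[C@]12O[C@H]1[C@@H](O)C(CO[Si](C)(C)C(C)(C)C)=CC2(OC)OC | intermediate
18 | (1'S,2'S,3'R)-trans-epoxy 4-nitrobenzoate ketal | C=C1CC[C@H]2C(C)(C)CCC[C@]2(C)[C@H]1C[C@]12O[C@H]1[C@H](OC(=O)c3ccc(cc3)[N+](=O)[O-])C(CO[Si](C)(C)C(C)(C)C)=CC2(OC)OC | intermediate
19 | (1'S,2'S,3'R)-trans-epoxy alcohol ketal | C=C1CC[C@H]2C(C)(C)CCC[C@]2(C)[C@H]1C[C@]12O[C@H]1[C@H](O)C(CO[Si](C)(C)C(C)(C)C)=CC2(OC)OC | intermediate
20 | (1'S,2'S,3'R)-1'-albicanyl-1',2'-epoxy-3'-hydroxy-4'-(hydroxymethyl)cyclohex-4'-en-6'-one | C=C1CC[C@H]2C(C)(C)CCC[C@]2(C)[C@H]1C[C@]12O[C@H]1[C@H](O)C(CO)=CC2=O | intermediate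
21 | (R)-mevalonolactone | O=C1C[C@](C)(O)CCO1 | starting material
22 | potassium (R)-mevalonate | [K+].[O-]C(=O)C[C@](C)(O)CCO | intermediate
23 | benzyl (R)-mevalonate | O=C(OCc1ccccc1)C[C@](C)(O)CCO | intermediate
24 | (R)-5-benzyloxy-3-hydroxy-3-methyl-5-oxopentanoic acid | O=C(OCc1ccccc1)C[C@](C)(O)CC(=O)O | intermediate
25 | benzyl 2-(trimethylsilyl)ethyl (S)-3-hydroxy-3-methylglutarate | O=C(OCc1ccccc1)C[C@](C)(O)CC(=O)OCC[Si](C)(C)C | intermediate
26 | (S)-3-hydroxy-3-methyl-5-oxo-5-[2-(trimethylsilyl)ethoxy]pentanoic acid | OC(=O)C[C@](C)(O)CC(=O)OCC[Si](C)(C)C | intermediate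
27 | 2-(trimethylsilyl)ethyl ester of the target (same spatial arrangement at C3'') | C=C1CC[C@H]2C(C)(C)CCC[C@]2(C)[C@H]1C[C@]12O[C@H]1[C@H](O)C(COC(=O)C[C@](C)(O)CC(=O)OCC[Si](C)(C)C)=CC2=O | intermediate
28 | target: (3''R)-3-hydroxy-3-methylglutaric acid mono ester of diol 20 at the primary hydroxyl | C=C1CC[C@H]2C(C)(C)CCC[C@]2(C)[C@H]1C[C@]12O[C@H]1[C@H](O)C(COC(=O)C[C@](C)(O)CC(=O)O)=CC2=O | target

## Step count and least certain steps

Total: 19 steps. Longest linear sequence: 13 steps (steps 1, 2, 3, 6–13, 18, 19).

Step 8 (key step). Oxidation may go to the side chain instead (methoxylation at C11 or at the CH2OSi carbon), or stall through poor solubility of the lipophilic arene and electrode fouling. Fallback, from 4 back to 15: bromoboration of the alkyne of 4 with B-bromo-9-borabicyclo[3.3.1]nonane and protonolysis with acetic acid would give the 2-bromo-1-alkene F1 (the C8=C12 alkene is not haloborated). Bromine–lithium exchange, addition to 7 and O-methylation as in step 5 would give the terpenoid alkenyl carbene complex F2. Benzannulation with tert-butyldimethyl(prop-2-yn-1-yloxy)silane then places the hydroxyl at C3' and the methoxy group at C6' (the regioisomeric phenol F3). Oxidation of F3 with PhI(OAc)2 in methanol makes the phenolic carbon the ketone and the para carbon the dimethyl ketal, giving 15 with its regiochemistry fixed by construction.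

Step 9. The wrong ketal may ionise, or hydrolysis may run on to the quinone, because the electronic preference for C3' rests only on alkyl versus CH2OSi. Fallback, from 14 back to 20: the regioisomeric monoketal F4 (C6' ketone, C3' ketal) is not discarded. Its C1'=C2' alkene is the one open to Weitz–Scheffer epoxidation, since its β-carbon C2' is unsubstituted. Trityl hydroperoxide with NaN(SiMe3)2 and the appropriate diisopropyl tartrate (or t-BuOOH/DBU followed by separation of the two epoxide diastereomers) would give the epoxy ketone F5. Aqueous HF would give the epoxyquinone alcohol F6, and NaBH(OAc)3, bound by the free CH2OH, would reduce the adjacent C3' carbonyl to 20; if the cis alcohol formed, it would be inverted as in step 12.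

Step 11. Oxygen may be delivered to C4'=C5' as well, a second epoxidation may follow, or the dienol may aromatise by loss of methanol under the metal catalyst. Fallback, from 16 back to 20: Bu4NF would give the dienediol F8. Selective acetylation of the primary hydroxyl (Ac2O, 2,4,6-collidine, −40 °C) would give the monoacetate F9, whose C4'=C5' alkene is now an allylic ester and clearly less nucleophilic. The same directed epoxidation would give the cis-epoxy alcohol acetate F10. Mitsunobu inversion would give the 4-nitrobenzoate F11, and K2CO3 in methanol would cleave both esters to the trans-epoxy diol ketal F12. Dilute aqueous acid would then unmask the enone to 20.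

Step 10. Facial discrimination between two sp2 flanks that differ only in the α-substituent may be poor, and the product can aromatise on work-up. Fallback, from 15 back to 16: Luche reduction (NaBH4, CeCl3·7H2O, MeOH, −78 °C) would give 16 together with its C3' epimer F7. The two are diastereomers because of the decalin and would be separated by chromatography; F7 would be reoxidised to 15 with MnO2 and recycled.

Step 19. Fluoride may promote migration of the acyl group to the C3' hydroxyl or attack the epoxy enone before the silylethyl ester has fragmented. Fallback, from 20 back to 28: acylation of the primary hydroxyl of 20 with 3-hydroxy-3-methylglutaric anhydride (pyridine, catalytic DMAP) needs no deprotection and would give 28 together with its C3'' epimer F13; the two would be separated by preparative reversed-phase HPLC.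

## Further compounds

F1 | step 8 | 2-bromo-3-albicanylprop-1-ene | C=C1CC[C@H]2C(C)(C)CCC[C@]2(C)[C@H]1CC(Br)=C
F2 | step 8 | pentacarbonyl[methoxy(3-albicanylprop-1-en-2-yl)carbene]chromium | C=C1CC[C@H]2C(C)(C)CCC[C@]2(C)[C@H]1CC(=C)C(OC)=[Cr](=C=O)(=C=O)(=C=O)(=C=O)=C=O
F3 | step 8 | 5-albicanyl-4-methoxy-2-[(tert-butyldimethylsilyloxy)methyl]phenol (OH at C3', OMe at C6') | C=C1CC[C@H]2C(C)(C)CCC[C@]2(C)[C@H]1Cc1cc(O)c(CO[Si](C)(C)C(C)(C)C)cc1OC
F4 | step 9 | 2-albicanyl-4,4-dimethoxy-5-[(tert-butyldimethylsilyloxy)methyl]cyclohexa-2,5-dien-1-one (C6' ketone, C3' ketal) | C=C1CC[C@H]2C(C)(C)CCC[C@]2(C)[C@H]1CC1=CC(OC)(OC)C(CO[Si](C)(C)C(C)(C)C)=CC1=O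
F5 | step 9 | (1'S,2'R)-1',2'-epoxide of F4 | C=C1CC[C@H]2C(C)(C)CCC[C@]2(C)[C@H]1C[C@]12O[C@H]1C(OC)(OC)C(CO[Si](C)(C)C(C)(C)C)=CC2=O
F6 | step 9 | (1'S,2'R)-1'-albicanyl-1',2'-epoxy-4'-(hydroxymethyl)cyclohex-4'-ene-3',6'-dione | C=C1CC[C@H]2C(C)(C)CCC[C@]2(C)[C@H]1C[C@]12O[C@H]1C(=O)C(CO)=CC2=O
F7 | step 10 | (3'S)-dienol, C3' epimer of 16 | C=C1CC[C@H]2C(C)(C)CCC[C@]2(C)[C@H]1CC1=C[C@H](O)C(CO[Si](C)(C)C(C)(C)C)=CC1(OC)OC
F8 | step 11 | (3'R)-dienediol (16 without the silyl group) | C=C1CC[C@H]2C(C)(C)CCC[C@]2(C)[C@H]1CC1=C[C@@H](O)C(CO)=CC1(OC)OC
F9 | step 11 | primary monoacetate of F8 | C=C1CC[C@H]2C(C)(C)CCC[C@]2(C)[C@H]1CC1=C[C@@H](O)C(COC(C)=O)=CC1(OC)OC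
F10 | step 11 | (1'S,2'S,3'S)-cis-epoxy alcohol acetate ketal | C=C1CC[C@H]2C(C)(C)CCC[C@]2(C)[C@H]1C[C@]12O[C@H]1[C@@H](O)C(COC(C)=O)=CC2(OC)OC
F11 | step 11 | (1'S,2'S,3'R)-trans-epoxy 4-nitrobenzoate acetate ketal | C=C1CC[C@H]2C(C)(C)CCC[C@]2(C)[C@H]1C[C@]12O[C@H]1[C@H](OC(=O)c3ccc(cc3)[N+](=O)[O-])C(COC(C)=O)=CC2(OC)OC
F12 | step 11 | (1'S,2'S,3'R)-trans-epoxy diol ketal | C=C1CC[C@H]2C(C)(C)CCC[C@]2(C)[C@H]1C[C@]12O[C@H]1[C@H](O)C(CO)=CC2(OC)OC
F13 | step 19 | C3'' epimer of 28 | C=C1CC[C@H]2C(C)(C)CCC[C@]2(C)[C@H]1C[C@]12O[C@H]1[C@H](O)C(COC(=O)C[C@@](C)(O)CC(=O)O)=CC2=O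
A1 | alternative 1 | (2E,9E,11E)-3,8,8-trimethyl-12-(tert-butyldimethylsilyloxy)dodeca-2,9,11-trienal | O=C/C=C(C)/CCCC(C)(C)/C=C/C=C/O[Si](C)(C)C(C)(C)C
A2 | alternative 1 | 8β-silyloxy-12-nordrim-6-en-11-al | [C@H]1(O[Si](C)(C)C(C)(C)C)C=C[C@H]2C(C)(C)CCC[C@]2(C)[C@H]1C=O
A3 | alternative 2 | acyclic (Z)-β-iodoenone epoxy aldehyde | C=C1CC[C@H]2C(C)(C)CCC[C@]2(C)[C@H]1C[C@@]1(O[C@H]1C=O)C(=O)/C=C(I)/COCc1ccc(OC)cc1
A4 | alternative 2 | epoxyquinol 4-methoxybenzyl ether | C=C1CC[C@H]2C(C)(C)CCC[C@]2(C)[C@H]1C[C@]12O[C@H]1[C@H](O)C(COCc3ccc(OC)cc3)=CC2=O
A5 | alternative 3 | (S)-epoxyfarnesyl dimethoxyarene | CC1(C)O[C@H]1CC/C(C)=C/CC/C(C)=C/Cc1cc(OC)c(CO[Si](C)(C)C(C)(C)C)cc1OC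
A6 | alternative 3 | 3β-hydroxyalbicanyl dimethoxyarene | C=C1CC[C@H]2C(C)(C)[C@@H](O)CC[C@]2(C)[C@H]1Cc1cc(OC)c(CO[Si](C)(C)C(C)(C)C)cc1OC
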